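**Retrosynthetic overview**
1. Acetate ⇐ 6β-alcohol ⇐ trans-decal-6-one; only an ester and a hydride are added after ring A, so no ring is formed later.
2. Ring A (C1–C5, C10) ⇐ monocyclic hydroxy-enone + C6 Grignard reagent in one flask: C10–C1 by alkoxide-directed 1,4-addition at the future quaternary C10, then C4–C5 by capture of a C4 tertiary cation by the C5=C6 silyl enol ether (formal [4+2] annulation across C10=C5).
3. Hydroxy-enone ⇐ mirror-symmetric p-quinol by enantioselective copper hydride desymmetrisation (sets C8 and C9); p-quinol ⇐ quinone monoketal + vinyl Grignard + preformed lactam triflate (B-alkyl Suzuki, C12–C13).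
4. Enabling feature: ring B (C5–C10) is a latent 4-hydroxy-3,5-dimethylcyclohexa-2,5-dienone (C9 carbinol flanked by methyl-bearing C8 and C10, para to the C6 oxygen). The C9 oxygen is cis to C1 and steers the C10–C1 bond; C5 is alpha to the C6 carbonyl (nucleophile towards C4, then epimerisable to the trans fusion); C4 is a gem-dimethyl carbon (tertiary cation).
5. Ring order: lactam ring (bought as tetramic acid, coupled as a unit), ring B (aromatic ring of a phenol), ring A last.

Key step: step 10

Remark: carbon labels C1–C16 follow the terpenoid numbering of the target (ring A = C1–C5 + C10, ring B = C5–C10, C11–C12 linker, lactam = C13–C16 + N); alpha/beta mean below/above the decalin drawn with the C10 methyl up (beta).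

Step 1
Reactants: 1 4-methoxy-2,6-dimethylphenol
Product: 2 4,4-dimethoxy-2,6-dimethylcyclohexa-2,5-dien-1-one
Conditions: PhI(OAc)2 (1.1 equiv), MeOH, 0 °C
Reagents that add atoms: methanol, CO
Why: Hypervalent-iodine oxidative dearomatisation of a para-methoxyphenol in methanol (quinone monoketal formation) should trap the phenoxonium ion at the methoxy-bearing carbon, leaving the only carbonyl flanked by the two methyl groups; no stereocentre is formed.

Step 2
Reactants: 2 4,4-dimethoxy-2,6-dimethylcyclohexa-2,5-dien-1-one; 3 vinylmagnesium bromide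
Product: 4 1-ethenyl-4,4-dimethoxy-2,6-dimethylcyclohexa-2,5-dien-1-ol
Conditions: THF, −78 → 0 °C; aq. NaHCO3
Reagents that add atoms: none
Why: Grignard 1,2-addition to the single, non-enolisable carbonyl should install C11–C12 and the future C9 carbinol while the ketal masks the future C6 carbonyl; the product keeps its mirror plane, so no stereocentre arises.

Step 3
Reactants: 5 tert-butyl 2,4-dioxopyrrolidine-1-carboxylate
Product: 6 tert-butyl 2-oxo-4-(trifluoromethylsulfonyloxy)-2,5-dihydro-1H-pyrrole-1-carboxylate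
Conditions: Tf2O (1.1 equiv), i-Pr2NEt, CH2Cl2, −78 °C
Reagents that add atoms: trifluoromethanesulfonic anhydride, O=S(=O)(OS(=O)(=O)C(F)(F)F)C(F)(F)F
Why: O-sulfonylation of the enolised vinylogous acid (tetramic acid) should give the vinyl triflate, a standard cross-coupling partner that brings the lactam ring in preformed; no stereocentre.

Step 4
Reactants: 4 1-ethenyl-4,4-dimethoxy-2,6-dimethylcyclohexa-2,5-dien-1-ol; 6 tert-butyl 2-oxo-4-(trifluoromethylsulfonyloxy)-2,5-dihydro-1H-pyrrole-1-carboxylate
Product: 8 tert-butyl 4-[2-(1-hydroxy-4,4-dimethoxy-2,6-dimethylcyclohexa-2,5-dien-1-yl)ethyl]-2-oxo-2,5-dihydro-1H-pyrrole-1-carboxylate, via alkylborane 7 (not isolated)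
Conditions: 9-BBN (2.5 equiv), THF, rt → 50 °C; then 6, Pd(dppf)Cl2 (5 mol%), K3PO4 (aq.), DMF, rt
Reagents that add atoms: none
Why: Anti-Markovnikov hydroboration of the only monosubstituted alkene (the ring alkenes are trisubstituted and the ketal leaves no carbonyl for the borane to reduce) followed by B-alkyl Suzuki–Miyaura coupling with the vinyl triflate should form the C12–C13 bond; no stereocentre.

Step 5
Reactants: 8 tert-butyl 4-[2-(1-hydroxy-4,4-dimethoxy-2,6-dimethylcyclohexa-2,5-dien-1-yl)ethyl]-2-oxo-2,5-dihydro-1H-pyrrole-1-carboxylate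
Product: 9 4-[2-(1-hydroxy-2,6-dimethyl-4-oxocyclohexa-2,5-dien-1-yl)ethyl]-1,5-dihydro-2H-pyrrol-2-one
Conditions: TFA/CH2Cl2/H2O (10:10:1), 0 °C → rt
Reagents that add atoms: water, O
Why: Acidolysis should remove the Boc group and hydrolyse the dienyl dimethyl ketal to the cross-conjugated dienone (standard quinol-ketal hydrolysis), unveiling the prochiral p-quinol, whose 3,5-dimethyl pattern blocks a dienone–phenol rearrangement.

Step 6
Reactants: 9 4-[2-(1-hydroxy-2,6-dimethyl-4-oxocyclohexa-2,5-dien-1-yl)ethyl]-1,5-dihydro-2H-pyrrol-2-one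
Product: 10 4-{2-[2,6-dimethyl-4-oxo-1-(triethylsilyloxy)cyclohexa-2,5-dien-1-yl]ethyl}-1,5-dihydro-2H-pyrrol-2-one
Conditions: TESOTf (2.5 equiv), 2,6-lutidine, CH2Cl2, −78 → 0 °C; then MeOH, aq. NaHCO3
Reagents that add atoms: triethylsilyl trifluoromethanesulfonate, CC[Si](CC)(CC)OS(=O)(=O)C(F)(F)F
Why: Silyl triflate silylation of the hindered tertiary alcohol (transient silylation of the lactam is reversed in the methanolic work-up) should place a bulky group on the oxygen face of both enone arms for step 7; no stereocentre.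

Step 7
Reactants: 10 4-{2-[2,6-dimethyl-4-oxo-1-(triethylsilyloxy)cyclohexa-2,5-dien-1-yl]ethyl}-1,5-dihydro-2H-pyrrol-2-one
Product: 12 4-{2-[(1R,6R)-1-hydroxy-2,6-dimethyl-4-oxocyclohex-2-en-1-yl]ethyl}-1,5-dihydro-2H-pyrrol-2-one, via silyl dienol ether 11 (not isolated)
Conditions: Cu(OAc)2 (5 mol%), (S)-p-Tol-BINAP or its antipode (5.5 mol%), (MeO)2MeSiH (3 equiv), toluene, 0 °C → rt; then TBAF, AcOH, THF, 0 °C
Reagents that add atoms: none
Why: Copper hydride asymmetric conjugate reduction, used as desymmetrisation of a prochiral cyclohexa-2,5-dienone, should have the chiral catalyst select one enantiotopic enone arm (the ligand antipode that leads to the (1R,6R) product is used) while hydride enters C8 anti to the bulky, electron-withdrawing C9 siloxy group, so that the C8 methyl ends cis to the C9 oxygen and C8 and C9 are set together; the product stays masked as dienol silyl ether 11 (no over-reduction, and the unsaturated lactam is a far poorer acceptor than the enone) until fluoride frees ketone and tertiary alcohol.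

Step 8
Reactants: 13 5-bromo-2-methylpent-2-ene
Product: 14 5-bromo-2-methoxy-2-methylpentane
Conditions: MeOH (solvent), Amberlyst-15 (cat.), 40 °C
Reagents that add atoms: methanol, CO
Why: Acid-catalysed Markovnikov addition of methanol to the trisubstituted alkene (tertiary ether formation) should give the tertiary methyl ether that later serves as the C4 cation precursor, the primary bromide being inert; no stereocentre.

Step 9
Reactants: 14 5-bromo-2-methoxy-2-methylpentane
Product: 15 (4-methoxy-4-methylpentyl)magnesium bromide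
Conditions: Mg turnings, THF, 35 °C
Reagents that add atoms: magnesium, [Mg]
Why: Grignard formation at the primary bromide should be clean because the delta-methoxy group offers no elimination pathway.

Step 10
Reactants: 12 4-{2-[(1R,6R)-1-hydroxy-2,6-dimethyl-4-oxocyclohex-2-en-1-yl]ethyl}-1,5-dihydro-2H-pyrrol-2-one; 15 (4-methoxy-4-methylpentyl)magnesium bromide
Product: 19 4-{2-[(1R,2R,4aS,8aS)-1-hydroxy-2,5,5,8a-tetramethyl-4-oxodecahydronaphthalen-1-yl]ethyl}-1,5-dihydro-2H-pyrrol-2-one, via bromomagnesium enolate 16 (not isolated), via silyl enol ether 17 (not isolated), via cis-fused silyl ketone 18 (not isolated)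
Conditions: t-BuMgCl (2.05 equiv), THF, −78 °C; 15 (1.3 equiv), −78 → −20 °C; TMSCl, Et3N, −78 °C → rt; evaporate, CH2Cl2; TiCl4 (3 equiv), −78 → −40 °C; then NaOMe, MeOH, 40 °C
Reagents that add atoms: none
Why: Mechanism: the C9 magnesium alkoxide binds Grignard reagent 15 and delivers its alkyl group to C10 on the oxygen-bearing face (1,4-addition), the resulting C5=C6 magnesium enolate 16 is silylated to 17, TiCl4 then ionises the tertiary methyl ether to the C4 cation, and C5 of the silyl enol ether captures it with loss of Me3SiCl to give ketone 18. The closest known reaction types are the ligand-assisted (alkoxide-directed) 1,4-addition of Grignard reagents to 4-oxido enones and the Lewis-acid-mediated alpha-tert-alkylation of silyl enol ethers (Reetz alkylation, silyl-enol-ether-terminated cation cyclisation), run here in one flask as a formal [4+2] annulation of a C6 unit across C10=C5. Ring A (C10, C1, C2, C3, C4, C5) closes at C4–C5 in a 6-(enol-exo) mode, the enol carbon attacking the exocyclic trigonal C4 cation through a chair-like transition state. C10 is controlled by the C9 alkoxide (C1 enters cis to O9, so the C10 methyl ends trans to it), and C5 is controlled thermodynamically: it is alpha to the C6 ketone, and NaOMe equilibrates the expected kinetic cis-fused ketone 18 to the trans-decalin (5S), in which C1 and C4 are both equatorial on ring B, whereas the cis isomer must place either C4 1,3-diaxial to the C9 oxygen or, after ring flip, the C9 side chain and the C8 methyl axial. The step needs 1,4- rather than 1,2-addition and an untouched lactam (secured by alkoxide delivery and by the lactam being present as its N-magnesio amidate), alkylation at C5 rather than C7 (secured by the enolate regiochemistry handed over from the conjugate addition), and ionisation at C4 rather than C9 (a tertiary OSiMe3 group is a far poorer Lewis base and leaving group than OMe). The methanolic base also removes the O- and N-silyl groups.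

Step 11
Reactants: 19 4-{2-[(1R,2R,4aS,8aS)-1-hydroxy-2,5,5,8a-tetramethyl-4-oxodecahydronaphthalen-1-yl]ethyl}-1,5-dihydro-2H-pyrrol-2-one
Product: 20 4-{2-[(1R,2R,4R,4aS,8aS)-1,4-dihydroxy-2,5,5,8a-tetramethyldecahydronaphthalen-1-yl]ethyl}-1,5-dihydro-2H-pyrrol-2-one
Conditions: NaBH4, MeOH, −20 → 0 °C
Reagents that add atoms: none
Why: Borohydride reduction of the C6 ketone should occur from the alpha face (equatorial attack), because the beta face is screened by the 1,3-diaxial C4 and C10 methyl groups, giving the axial 6-beta alcohol (6R), while the unsaturated lactam is inert to NaBH4.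

Step 12
Reactants: 20 4-{2-[(1R,2R,4R,4aS,8aS)-1,4-dihydroxy-2,5,5,8a-tetramethyldecahydronaphthalen-1-yl]ethyl}-1,5-dihydro-2H-pyrrol-2-one
Product: 21 (1R,3R,4R,4aS,8aS)-4-hydroxy-3,4a,8,8-tetramethyl-4-[2-(5-oxo-2,5-dihydro-1H-pyrrol-3-yl)ethyl]decahydronaphthalen-1-yl acetate
Conditions: Ac2O, DMAP, pyridine, 40 °C
Reagents that add atoms: acetic anhydride, CC(=O)OC(C)=O
Why: DMAP-catalysed acetylation should be selective for the secondary C6 alcohol over the hindered tertiary C9 alcohol and the weakly nucleophilic lactam N–H (any N-acetyl imide is far more labile than the hindered ester and is removed in a mild methanolic work-up); no stereocentre is touched.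

**Compound list**
1 | 4-methoxy-2,6-dimethylphenol | COc1cc(C)c(O)c(C)c1 | starting material
2 | 4,4-dimethoxy-2,6-dimethylcyclohexa-2,5-dien-1-one | COC1(OC)C=C(C)C(=O)C(C)=C1 | intermediate
3 | vinylmagnesium bromide | C=C[Mg]Br | starting material
4 | 1-ethenyl-4,4-dimethoxy-2,6-dimethylcyclohexa-2,5-dien-1-ol | COC1(OC)C=C(C)C(O)(C=C)C(C)=C1 | intermediate
5 | tert-butyl 2,4-dioxopyrrolidine-1-carboxylate | CC(C)(C)OC(=O)N1CC(=O)CC1=O | starting material
6 | tert-butyl 2-oxo-4-(trifluoromethylsulfonyloxy)-2,5-dihydro-1H-pyrrole-1-carboxylate | CC(C)(C)OC(=O)N1CC(OS(=O)(=O)C(F)(F)F)=CC1=O | intermediate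
7 | 1-[2-(9-borabicyclo[3.3.1]nonan-9-yl)ethyl]-4,4-dimethoxy-2,6-dimethylcyclohexa-2,5-dien-1-ol | COC1(OC)C=C(C)C(O)(CCB2C3CCCC2CCC3)C(C)=C1 | intermediate
8 | tert-butyl 4-[2-(1-hydroxy-4,4-dimethoxy-2,6-dimethylcyclohexa-2,5-dien-1-yl)ethyl]-2-oxo-2,5-dihydro-1H-pyrrole-1-carboxylate | COC1(OC)C=C(C)C(O)(CCC2=CC(=O)N(C(=O)OC(C)(C)C)C2)C(C)=C1 | intermediate
9 | 4-[2-(1-hydroxy-2,6-dimethyl-4-oxocyclohexa-2,5-dien-1-yl)ethyl]-1,5-dihydro-2H-pyrrol-2-one | CC1=CC(=O)C=C(C)C1(O)CCC1=CC(=O)NC1 | intermediate
10 | 4-{2-[2,6-dimethyl-4-oxo-1-(triethylsilyloxy)cyclohexa-2,5-dien-1-yl]ethyl}-1,5-dihydro-2H-pyrrol-2-one | CC[Si](CC)(CC)OC1(CCC2=CC(=O)NC2)C(C)=CC(=O)C=C1C | intermediate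
11 | 4-{2-[(1R,6R)-4-[dimethoxy(methyl)silyl]oxy-2,6-dimethyl-1-(triethylsilyloxy)cyclohexa-2,4-dien-1-yl]ethyl}-1,5-dihydro-2H-pyrrol-2-one | CO[Si](C)(OC)OC1=C[C@@H](C)[C@](O[Si](CC)(CC)CC)(CCC2=CC(=O)NC2)C(C)=C1 | intermediate
12 | 4-{2-[(1R,6R)-1-hydroxy-2,6-dimethyl-4-oxocyclohex-2-en-1-yl]ethyl}-1,5-dihydro-2H-pyrrol-2-one | O=C1C[C@@H](C)[C@](O)(CCC2=CC(=O)NC2)C(C)=C1 | intermediate
13 | 5-bromo-2-methylpent-2-ene | CC(C)=CCCBr | starting material
14 | 5-bromo-2-methoxy-2-methylpentane | COC(C)(C)CCCBr | intermediate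
15 | (4-methoxy-4-methylpentyl)magnesium bromide | COC(C)(C)CCC[Mg]Br | intermediate
16 | bromomagnesium C5=C6 enolate of the 1,4-adduct, (1R,2S,6R) on the cyclohexene ring, with C9–OMgCl and lactam N–MgCl | C1=C(O[Mg]Br)C[C@@H](C)[C@](O[Mg]Cl)(CCC2=CC(=O)N([Mg]Cl)C2)[C@@]1(C)CCCC(C)(C)OC | intermediate
17 | 4-{2-[(1R,2S,6R)-2-(4-methoxy-4-methylpentyl)-2,6-dimethyl-1,4-bis(trimethylsilyloxy)cyclohex-3-en-1-yl]ethyl}-1-(trimethylsilyl)-1,5-dihydro-2H-pyrrol-2-one | C1=C(O[Si](C)(C)C)C[C@@H](C)[C@](O[Si](C)(C)C)(CCC2=CC(=O)N([Si](C)(C)C)C2)[C@@]1(C)CCCC(C)(C)OC | intermediate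
18 | 4-{2-[(1R,2R,4aR,8aS)-2,5,5,8a-tetramethyl-4-oxo-1-(trimethylsilyloxy)decahydronaphthalen-1-yl]ethyl}-1-(trimethylsilyl)-1,5-dihydro-2H-pyrrol-2-one (cis-fused, C5 epimer) | O=C1C[C@@H](C)[C@](O[Si](C)(C)C)(CCC2=CC(=O)N([Si](C)(C)C)C2)[C@@]2(C)CCCC(C)(C)[C@@H]12 | intermediate
19 | 4-{2-[(1R,2R,4aS,8aS)-1-hydroxy-2,5,5,8a-tetramethyl-4-oxodecahydronaphthalen-1-yl]ethyl}-1,5-dihydro-2H-pyrrol-2-one | O=C1C[C@@H](C)[C@](O)(CCC2=CC(=O)NC2)[C@@]2(C)CCCC(C)(C)[C@H]12 | intermediate
20 | 4-{2-[(1R,2R,4R,4aS,8aS)-1,4-dihydroxy-2,5,5,8a-tetramethyldecahydronaphthalen-1-yl]ethyl}-1,5-dihydro-2H-pyrrol-2-one | O[C@@H]1C[C@@H](C)[C@](O)(CCC2=CC(=O)NC2)[C@@]2(C)CCCC(C)(C)[C@H]12 | intermediate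
21 | (1R,3R,4R,4aS,8aS)-4-hydroxy-3,4a,8,8-tetramethyl-4-[2-(5-oxo-2,5-dihydro-1H-pyrrol-3-yl)ethyl]decahydronaphthalen-1-yl acetate | CC(=O)O[C@@H]1C[C@@H](C)[C@](O)(CCC2=CC(=O)NC2)[C@@]2(C)CCCC(C)(C)[C@H]12 | target

**Step count and risks**
Total steps: 12. Longest linear sequence: 9 steps (1, 2, 4, 5, 6, 7, 10, 11, 12); side branches are step 3 (triflate) and steps 8–9 (Grignard reagent).

Steps most likely to fail:

Step 10 (key step). The Grignard reagent may add 1,2 to the C6 carbonyl or fail to reach the fully substituted beta-carbon next to the C9 carbinol. On the closure side, the C4 cation may lose a proton or be captured by the C9 oxygen instead of C5. The fallback sets out from 12 and comes back at 19, replacing alkoxide delivery by a covalent radical tether and the cationic closure by an aldol condensation. Ethyl vinyl ether and NBS should convert 12 into bromoacetal F1. Bu3SnH/AIBN should then give, by 5-exo radical cyclisation onto C10 (Ueno–Stork cyclisation), the cis-fused bicyclic acetal F2, in which C1 is forced cis to O9 and C10 is quaternary. Aqueous acid should give lactol F3, and Wittig olefination with Ph3P=CHC(O)CH3 should open it to enone F4. Chemoselective conjugate reduction with [CuH(PPh3)]6 should give diketone F5. KOH/MeOH aldol condensation of C5 onto the C4 carbonyl should close ring A, still the last ring, as bicyclic enone F6. Me2CuLi/TMSCl should add the second C4 methyl group, and NaOMe equilibration of C5 should give 19.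

Step 7. Hydride delivery may show poor facial selectivity relative to the C9 siloxy group, the two enantiotopic enone arms may be discriminated incompletely, or reduction may go further. The fallback sets out from 9 and comes back at 12. The unprotected p-quinol is desymmetrised biocatalytically with an ene-reductase of the Old Yellow Enzyme family (NADPH recycled with glucose and glucose dehydrogenase). A panel is screened for the enzyme whose pocket, rather than substrate bias, dictates arm and face. This gives 12 directly, without the silyl ether of step 6 and without a new compound.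

Step 4. Hydroboration of the neopentyl-type vinyl group may be slow, and the electron-poor triflate 6 may hydrolyse under the aqueous base of the coupling. The fallback sets out from 4 and comes back at 8. Hydroboration with 9-BBN and oxidation with NaBO3 should give diol F7. Appel iodination (I2, PPh3, imidazole) should give iodide F8. Base-free nickel-catalysed reductive cross-electrophile coupling of F8 with 6 (NiBr2(dme), 4,4'-di-tert-butyl-2,2'-bipyridine, Mn, DMA) should give 8.

Further compounds
F0 | step 7 | none | none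
F1 | step 10 | bromoacetal of 12: 4-{2-[(1R,6R)-1-(2-bromo-1-ethoxyethoxy)-2,6-dimethyl-4-oxocyclohex-2-en-1-yl]ethyl}-1,5-dihydro-2H-pyrrol-2-one (both acetal epimers) | O=C1C[C@@H](C)[C@](OC(OCC)CBr)(CCC2=CC(=O)NC2)C(C)=C1
F2 | step 10 | cis-fused bicyclic ethoxy acetal (tetrahydrofuran ring O9–C2–C1–C10–C9 on the C6 ketone; C8 and C9 as in 12, C10 as in 19; both acetal epimers) | O=C1C[C@@H](C)[C@@]2(CCC3=CC(=O)NC3)OC(OCC)C[C@@]2(C)C1
F3 | step 10 | lactol corresponding to F2 (OH in place of OEt; both epimers) | O=C1C[C@@H](C)[C@@]2(CCC3=CC(=O)NC3)OC(O)C[C@@]2(C)C1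
F4 | step 10 | ring-opened (E)-enone: C10 carries CH2–CH=CH–C(O)CH3, C9–OH free, C6 ketone | O=C1C[C@@H](C)[C@](O)(CCC2=CC(=O)NC2)[C@@](C)(C/C=C/C(C)=O)C1
F5 | step 10 | diketone: C10 carries the 4-oxopentyl chain, C9–OH free, C6 ketone | O=C1C[C@@H](C)[C@](O)(CCC2=CC(=O)NC2)[C@@](C)(CCCC(C)=O)C1
F6 | step 10 | bicyclic enone: ring A closed, C4=C5 double bond conjugated with the C6 ketone, one methyl on C4 | O=C1C[C@@H](C)[C@](O)(CCC2=CC(=O)NC2)[C@@]2(C)CCCC(C)=C12
F7 | step 4 | 1-(2-hydroxyethyl)-4,4-dimethoxy-2,6-dimethylcyclohexa-2,5-dien-1-ol | COC1(OC)C=C(C)C(O)(CCO)C(C)=C1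
F8 | step 4 | 1-(2-iodoethyl)-4,4-dimethoxy-2,6-dimethylcyclohexa-2,5-dien-1-ol | COC1(OC)C=C(C)C(O)(CCI)C(C)=C1
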